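4 questions on the dusk flask, and I take them through one subtraction.

| flask | substrate | free catalyst | impurity | temperature | remark | time |
|---|---|---|---|---|---|---|
| dusk | 20 mM | 1 mM | 1.2 mM | −20 °C | the very flask that is asked about, followed so far |  |
| dawn | 20 mM | 1 mM | 1.2 mM | −35 °C | run made earlier |  |
| flask | 20 mM | 1.0 mM | 1.2 mM | −20 °C |  | 20 min |

- dusk (time / min: target / %, substrate / %): 1.00: 19.9, 72.8; 3.00: 18.9, 72.2; 6.00: 21.1, 74.2; 8.00: 19.7, 72.8; 12.0: 21.1, 73.5
- dawn (time / min: target / %, substrate / %): 2.00: 11.3, 73.1; 6.00: 13.4, 71.8; 12.0: 12.3, 70.6; 15.0: 12.6, 72.4; 25.0: 13.7, 72.8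

(standard deviation of a reading: 1 percentage point)

- amber: at 20 min raise the temperature by 15 K, then wait 40 min
- grey: at 20 min take out 90 % of the target then present, then wait 40 min
- blue: change nothing and wait 40 min more
- red: at 20 min add free catalyst, 100 % of the amount charged, then wait 40 min

- target, in percent of the substrate first charged, at 20 min
- which option adds most target ("none" when 2 percentage points or less is all one gets) (amber / grey / blue / red / none)
- target present, with what was taken out counted in, in percent of the substrate first charged, after blue
- target present, with what was taken out counted in, in percent of the substrate first charged, after red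

- removed target is counted in
- the analysis behind the earlier runs scatters by 1 percentage point, standard deviation
- additions bring no volume worth counting

The dusk readings are flat from 1.00 min on, with target at 20.1 % and substrate at 73.1 % on average. The dawn flask, colder by 15.0 K, stalls with substrate at 72.1 %, so I read the stop as a count, not a clock.

Free catalyst charged minus impurity charged gives −0.200 mM in the dusk flask, and I call this the catalyst margin. I assume each impurity takes one catalyst for good. A negative margin then makes free catalyst the limiting reagent of the poisoning, and by this reckoning the dusk flask stops with 0.200 mM of impurity to spare.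

So I commit to 20.1 % now and the same after blue. Amber, grey and blue leave the margin negative, while red turns it to 0.800 mM, so I choose red. To use up the substrate read as remaining, each surviving catalyst then needs 18.3 turnovers in 40 min. That is a slower pace than the 5.38 turnovers per charged catalyst read from the dusk flask within 1.00 min. With target taking 74.9 % of the substrate used, as read from the dusk flask, I estimate 74.9 % after red.

Your forecast gives 20.1 % now, 20.1 % after blue, 72 % after red and red as the choice, holding that “the reaction has stopped, not slowed”. We part on red, where my figure is higher.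

The dusk flask gives 20.5 % at 20 min, 20.5 % after blue and 75.2 % after red. Red adds 55 percentage points, well beyond amber and grey, which add 4.2 points and 4.6 points.

    catalyst intermediate A + target → spent catalyst A (k = 0.210 M⁻¹ s⁻¹, Ea = 39.0 kJ mol⁻¹)
    target ⇌ isomer of the product (K = 0.330, k = 0.260 s⁻¹, Ea = 55.0 kJ mol⁻¹, ΔH = −43.0 kJ mol⁻¹)
    substrate + free catalyst ⇌ catalyst intermediate A (K = 170 M⁻¹, k = 73.0 M⁻¹ s⁻¹, Ea = 36.0 kJ mol⁻¹, ΔH = −42.0 kJ mol⁻¹)
    catalyst intermediate B → free catalyst + target (k = 2.00 s⁻¹, Ea = 53.0 kJ mol⁻¹)
    free catalyst + impurity → spent catalyst B (k = 390 M⁻¹ s⁻¹, Ea = 38.0 kJ mol⁻¹)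
    catalyst intermediate A ⇌ catalyst intermediate B (K = 6.80, k = 24.0 s⁻¹, Ea = 54.0 kJ mol⁻¹, ΔH = 3.00 kJ mol⁻¹)
    (constants at −20 °C)

The margin of −0.200 mM is, in size, 16.7 % of the impurity charge, and the dusk flask holds 16.7 % of its impurity charge at 20.0 min, with free catalyst at 0 % of its charge. The neighbour flask charged with 2.5 mM of free catalyst has a margin of 1.30 mM, which is 52.0 % of its catalyst. At 20.0 min that neighbour holds free catalyst at 51.9 % of its charge, substrate at 0 % and target at 75.2 %.

The readings are calculated for an exercise; scatter was added.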